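# Total synthesis proposal for (-)-(7R,8S,7'E)-3,4,5,5'-tetramethoxy-4',7-epoxy-8,3'-neolign-7'-ene-9,9'-diol

## Analysis of the target

- **Ring system.** The target is an 8,3'-neolignan with a 4',7-epoxy bridge. Ring A (3,4,5-trimethoxyphenyl) sits on C7, ring B (C1'–C6') is a benzene ring, and ring C is the dihydrofuran O–C7–C8–C3'–C4', fused to ring B along C3'–C4'.
- **Ring B pattern.** Ring B carries four substituents in a fixed order: the (E)-propenol chain on C1', C8 on C3', the ring oxygen on C4' and a methoxy group on C5'. Only C2' and C6' bear hydrogen.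
- **Stereocentres.** There are two, C7 (R) and C8 (S). They are adjacent, ring A and the C9 hydroxymethyl group are trans on ring C, and nothing else in the molecule can relay stereochemical information to them.
- **Sensitive groups.** The weakest bond is C7–O, which is benzylic to an electron-rich arene and has a phenoxide as leaving group. Strong acid, hydrogenolysis and dissolving metals are therefore excluded once ring C exists. The cinnamyl alcohol is sensitive to acid and oxidants and is best made last.
- **Difficulty.** The hard part is to combine absolute control over two neighbouring centres with an unambiguous 1,3,4,5-pattern on ring B.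
- **Feature used.** The plan rests on the pair of oxygen atoms on C4' and C5', with C4' at the ring fusion. This pattern is left when a furan, linked through C8–C7–O to an ethynyl ether, is converted into a phenol. Furan C2, C3, C4 and C5 become C3', C2', C1' and C6', the alkyne carbons become C4' and C5', and the furan oxygen becomes the C5' oxygen.

## Retrosynthetic reasoning

**Side chain (32 ⇒ 31 ⇒ 30).** The allylic alcohol of 32 is taken back to enoate 31, and 31 is cut at C7'=C8' to aldehyde 30. The chain goes first because it is the most fragile part, and because a formyl carbon on C1' is easy to carry in masked form. The forward steps must give only the E alkene and must reduce the ester 1,2 without touching C7–O.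

**Masks and the C5' methyl ether (30 ⇒ 29 ⇒ 28).** Compound 30 goes back to 29 by placing a dioxolane on the C1' aldehyde and a trityl group on O9. Both fall in one mild acid operation. Removing the C5' methyl group leads to phenol 28, whose free hydroxyl is exactly the function that the ring synthesis delivers.

**Rings B and C (28 ⇒ 23).**
- Three bonds are cut together, C3'–C4', C5'–C6' and C5'–O, which opens both rings and gives ethynyl ether 23, an isomer of 28.
- The cut is placed here because all four ring B substituents are then encoded in a 2,4-disubstituted furan and an O–C≡C–H unit. No aromatic substitution regiochemistry has to be solved.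
- C7 and C8 lie in the tether and take part in no bond change, so they can be fixed beforehand in an open chain.
- In the zigzag C9–C8–C7–ring A, a syn relation of furyl and oxygen becomes the trans relation on ring C.
- The forward reaction has three tasks. The furan, not ring A, must attack the activated alkyne. The hydroxyl must end on C5'. The reaction must outrun the decay of a benzylic ynol ether.

**Ethynyl ether (23 ⇒ 20 ⇒ 17 + 18).** Compound 23 is cut at O–C4' and traced through dichlorovinyl ether 20 to alcohol 17 and trichloroethylene 18, which supplies C4' and C5'. The C7–O bond is never broken, so C7 keeps its configuration.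

**O9 mask and C9 oxidation level (17 ⇒ 16 ⇒ 15).**
- O9 must be masked selectively beside the C7 hydroxyl.
- A silyl ether was considered and dropped. It would sit 1,3 to the potassium alkoxide 19 and could migrate from O9 to O7, after which the wrong oxygen would be vinylated.
- Trityl goes on the primary alcohol only, cannot migrate, tolerates hydride and alkyllithium bases, and saves a separate deprotection.
- Diol 16 comes from reductive removal of the auxiliary in 15.

**C7–C8 (15 ⇒ 11 + 12).** The aldol cut joins the two halves at the bond between the stereocentres and sets both in one auxiliary-controlled step. Minor isomers are diastereomers and can be removed. The syn product is the one needed, and the (R)-auxiliary gives C8 (S) and C7 (R).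

**Auxiliary and C8–C3' (11 ⇒ 8 + 9; 8 ⇒ 7 ⇒ 6).** Imide 11 is opened to acid 8 and oxazolidinone 9. Acid 8 is traced through ester 7 to iodofuran 6 by cutting the bond between C8 and furan C2. A palladium-catalysed enolate coupling was preferred for two reasons:
- furfuryl halides give rearranged substitution products;
- homologation of a furan aldehyde costs more steps.

**Furan pattern (6 ⇒ 5 ⇒ 1).**
- Acetal 6 comes from aldehyde 5, and 5 from furan-3-carbaldehyde 1 by functionalising the remote α-position. The carbon that becomes C7' is thus present from the start.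
- A furan bought with the carbonyl on C2 and a halogen on C4 has the right pattern but the wrong function on each carbon, and exchanging them is longer.
- A halogen kept on furan C4 as a handle would not survive the alkyllithium of step 10, hence the acetal.

## Alternatives that were turned down

**Alternative 1:**
- *Disconnection.* C7–C8. Ring B is a ready-made bromoarene whose C4' oxygen carries the 3,4,5-trimethoxybenzyl group and whose C3' carries a diazoacetate (aryldiazoacetate A1).
- *Forward key step.* A chiral dirhodium tetracarboxylate such as the appropriate enantiomer of Rh2(DOSP)4 turns A1 into a donor/acceptor carbene at C8. The carbene inserts into the O–CH2 C–H bond and closes ring C as the cis ester A2, with C7 set by the catalyst. Base must then invert C8 to the trans ester A3, followed by ester reduction and a Heck reaction on the bromide.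
- *For it.* The C–H bond is doubly activated, the reaction class is established for 2-aryl-2,3-dihydrobenzofuran-3-carboxylates, chirality is catalytic, and the route would need about two thirds of the steps. On step economy and on the source of chirality it is stronger than the chosen plan.
- *Against it here.*
  - The C4' oxygen is flanked by C3' and the C5' methoxy group, which twists the benzyloxy group out of plane in the catalyst pocket.
  - An insufficient enantiomer ratio cannot be upgraded by separating diastereomers.
  - The carbene can also attack electron-rich ring A.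
  - The C8 inversion runs through an enolate with the C4' phenoxide as β-leaving group, so ring opening and re-closure can erode C7.
- *Comparison.* The chosen plan is longer. In return, both centres come from one aldol as separable diastereomers, and neither is touched again.

**Alternative 2:**
- *Disconnection.* C8–C3' and C9–O, after C7–O has been made by an iridium-catalysed branched-selective allylic etherification that gives aryl allyl ether A4.
- *Forward key step.* Bu3SnH under air converts the carbon–iodine bond of A4 into the C3' aryl radical. This adds 5-exo to the vinyl group at C8, O2 captures the primary C9 radical, and PPh3 reduces the hydroperoxide to alcohol A5.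
- *For it.* It is the shortest of all the plans, C7 is set catalytically, the C9 oxygen arrives during ring closure, and A5 is one reduction away from the target. In brevity it is clearly superior.
- *Against it here.*
  - The phenol nucleophile is flanked by iodine and methoxy and is a poor partner for the allyliridium intermediate.
  - The branched ether of an electron-rich cinnamyl system can ionise and lose its configuration.
  - The radical step must balance hydrogen transfer from tin against cyclisation and O2 capture, while O2 also consumes the stannane and the acrylate is itself a radical acceptor.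
  - The trans relation depends only on 1,2-induction in the cyclisation.
- *Comparison.* The chosen plan concentrates its risk in one isomerisation with no stoichiometric reagent and needs no diastereoselective ring closure.

**Alternative 3:**
- *Disconnection.* O–C7, from bisphenol A6, which has only the C8 stereocentre.
- *Forward key step.* Ag2O oxidises the 4-alkyl-2,6-dimethoxyphenol of A6 to para-quinone methide A7. The ring B phenol adds to C7 and closes ring C, giving A8 with C7 trans to C8.
- *For it.* The step is mild and biomimetic, only one stereocentre has to be built, and the addition is reversible, so the trans isomer is favoured thermodynamically. In robustness of the ring closure it is at least equal to the chosen plan.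
- *Against it here.*
  - C8 still needs an auxiliary-based construction of comparable length.
  - A6 holds two oxidisable phenols.
  - A7 can tautomerise by loss of H8 to a styrene conjugated with both rings, which destroys the only stereocentre.
  - A8 still needs O-methylation of ring A and a Heck reaction for the chain.
- *Comparison.* The chosen plan has no intermediate in which C8 can become planar, and it brings the C1' carbon in from the start.

Key step: step 11

**Remarks.**
- Neolignan numbering (C1–C9, C1'–C9') is used for all intermediates. "Furan C2–C5" refers to the heterocycle before the key step.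
- BrZnCH2CO2Et (solution in THF) and Ph3P=CHCO2Et are taken as purchased reagents.

## Route

Step 1
Reactants: 1 furan-3-carbaldehyde
Product: 5 5-iodofuran-3-carbaldehyde, via amino alkoxide 2 (not isolated), via 5-lithio amino alkoxide 3 (not isolated), via 5-iodo amino alkoxide 4 (not isolated)
Conditions: morpholine, n-BuLi, THF, −78 °C; 1; s-BuLi, −78 °C; I2, −78 °C; H2O, 0 °C
Reagents that add atoms: iodine, [I][I]
Why: Directed metalation after in-flask masking of the aldehyde as an α-amino alkoxide: the bulky, non-chelating morpholino alkoxide shields H2, so s-BuLi should remove the remote α-proton H5. Iodine traps the carbon–lithium bond and water releases the aldehyde, which fixes the 2,4-pattern of the furan.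

Step 2
Reactants: 5 5-iodofuran-3-carbaldehyde
Product: 6 2-(5-iodofuran-3-yl)-1,3-dioxolane
Conditions: HOCH2CH2OH, PPTS (cat.), benzene, reflux, Dean–Stark
Reagents that add atoms: ethylene glycol, OCCO
Why: Acid-catalysed acetalisation with azeotropic removal of water; the weak acid spares the iodofuran. The acetal hides the electrophilic, ring-deactivating formyl group from the zinc, boron, potassium and lithium reagents that follow.

Step 3
Reactants: 6 2-(5-iodofuran-3-yl)-1,3-dioxolane
Product: 7 ethyl 2-[4-(1,3-dioxolan-2-yl)furan-2-yl]acetate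
Conditions: BrZnCH2CO2Et, Pd2(dba)3 (cat.), XPhos (cat.), THF, 45 °C
Reagents that add atoms: (2-ethoxy-2-oxoethyl)zinc bromide, CCOC(=O)C[Zn]Br
Why: Negishi-type coupling of a Reformatsky reagent with a heteroaryl iodide: oxidative addition of zerovalent palladium, transmetalation of the zinc enolate and reductive elimination form the C8–C3' bond. The nearly neutral zinc enolate leaves the acetal alone.

Step 4
Reactants: 7 ethyl 2-[4-(1,3-dioxolan-2-yl)furan-2-yl]acetate
Product: 8 2-[4-(1,3-dioxolan-2-yl)furan-2-yl]acetic acid
Conditions: LiOH, THF/H2O, 0 °C → rt; cold 1 M HCl to pH 4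
Reagents that add atoms: lithium hydroxide, [Li+].[OH-]
Why: Ester saponification; acidification is stopped at pH 4 in the cold so that the dioxolane is kept.

Step 5
Reactants: 8 2-[4-(1,3-dioxolan-2-yl)furan-2-yl]acetic acid, 9 (4R)-4-benzyl-1,3-oxazolidin-2-one
Product: 11 (4R)-4-benzyl-3-{2-[4-(1,3-dioxolan-2-yl)furan-2-yl]acetyl}-1,3-oxazolidin-2-one, via mixed pivalic anhydride 10 (not isolated)
Conditions: PivCl, Et3N, THF, −20 °C; LiCl, 9, −20 °C → rt
Reagents that add atoms: none
Why: N-acylation through a mixed anhydride under LiCl/Et3N; the oxazolidinone attacks the less hindered furylacetyl carbonyl. No strong base meets the acidic CH2 group.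

Step 6
Reactants: 11 (4R)-4-benzyl-3-{2-[4-(1,3-dioxolan-2-yl)furan-2-yl]acetyl}-1,3-oxazolidin-2-one, 12 3,4,5-trimethoxybenzaldehyde
Product: 15 (4R)-4-benzyl-3-{(2S,3R)-2-[4-(1,3-dioxolan-2-yl)furan-2-yl]-3-hydroxy-3-(3,4,5-trimethoxyphenyl)propanoyl}-1,3-oxazolidin-2-one, via boron enolate 13 (not isolated), via boron aldolate 14 (not isolated)
Conditions: Bu2BOTf, Et3N, CH2Cl2, −78 → 0 °C; 12, −78 → 0 °C; pH 7 buffer, MeOH, 30% H2O2, 0 °C
Reagents that add atoms: none
Why: Evans syn aldol: soft enolisation gives the (Z)-enolate 13, which reacts through a Zimmerman–Traxler chair with the auxiliary carbonyl turned away from the enolate oxygen. The benzyl group of the (R)-auxiliary blocks one enolate face, so C8 (S) and C7 (R) are set together in the syn relation. Acetals are routinely carried through this reaction, only a slight excess of Bu2BOTf is used, and the cold buffered peroxide work-up is short.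

Step 7
Reactants: 15 (4R)-4-benzyl-3-{(2S,3R)-2-[4-(1,3-dioxolan-2-yl)furan-2-yl]-3-hydroxy-3-(3,4,5-trimethoxyphenyl)propanoyl}-1,3-oxazolidin-2-one
Product: 16 (1R,2S)-2-[4-(1,3-dioxolan-2-yl)furan-2-yl]-1-(3,4,5-trimethoxyphenyl)propane-1,3-diol
Conditions: LiBH4, H2O (1 equiv), Et2O/THF, 0 °C
Reagents that add atoms: none
Why: Reductive cleavage of the imide at the exocyclic carbonyl brings C9 to the alcohol level. The cold, weakly basic medium should avoid retro-aldol cleavage and epimerisation at C8.

Step 8
Reactants: 16 (1R,2S)-2-[4-(1,3-dioxolan-2-yl)furan-2-yl]-1-(3,4,5-trimethoxyphenyl)propane-1,3-diol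
Product: 17 (1R,2S)-2-[4-(1,3-dioxolan-2-yl)furan-2-yl]-1-(3,4,5-trimethoxyphenyl)-3-(trityloxy)propan-1-ol
Conditions: TrCl, Et3N, DMAP (cat.), CH2Cl2, rt
Reagents that add atoms: trityl chloride, ClC(c1ccccc1)(c1ccccc1)c1ccccc1
Why: Tritylation is selective for the primary alcohol on steric grounds. Unlike a silyl group, trityl cannot migrate to the C7 alkoxide of step 9; it tolerates KH and n-BuLi and leaves in the acid of step 13.

Step 9
Reactants: 17 (1R,2S)-2-[4-(1,3-dioxolan-2-yl)furan-2-yl]-1-(3,4,5-trimethoxyphenyl)-3-(trityloxy)propan-1-ol, 18 trichloroethylene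
Product: 20 2-{5-[(1R,2S)-1-{[(E)-1,2-dichloroethenyl]oxy}-1-(3,4,5-trimethoxyphenyl)-3-(trityloxy)propan-2-yl]furan-3-yl}-1,3-dioxolane, via potassium alkoxide 19 (not isolated)
Conditions: KH, THF, 0 °C; 18, −50 °C → rt
Reagents that add atoms: none
Why: Dichlorovinyl ether synthesis from an alkoxide and trichloroethylene: base eliminates HCl from 18 to dichloroacetylene, alkoxide 19 adds to it in anti fashion, and protonation gives the (E)-1,2-dichlorovinyl ether. Only the O–H bond of 17 changes, so C7 is retained.

Step 10
Reactants: 20 2-{5-[(1R,2S)-1-{[(E)-1,2-dichloroethenyl]oxy}-1-(3,4,5-trimethoxyphenyl)-3-(trityloxy)propan-2-yl]furan-3-yl}-1,3-dioxolane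
Product: 23 2-{5-[(1R,2S)-1-(ethynyloxy)-1-(3,4,5-trimethoxyphenyl)-3-(trityloxy)propan-2-yl]furan-3-yl}-1,3-dioxolane, via chloroethynyl ether 21 (not isolated), via lithium acetylide 22 (not isolated)
Conditions: n-BuLi (2.5 equiv), Et2O, −78 → −40 °C; H2O, −78 °C; work-up and concentration below 0 °C
Reagents that add atoms: none
Why: β-Elimination of HCl gives 21, chlorine–lithium exchange gives 22, and protonation gives the terminal ynol ether; any lithiation of furan C5 is undone by the quench. Benzylic alkynyl ethers undergo a [3,3] shift and a retro-ene cleavage on warming, so 23 is kept cold and used at once.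

Step 11
Reactants: 23 2-{5-[(1R,2S)-1-(ethynyloxy)-1-(3,4,5-trimethoxyphenyl)-3-(trityloxy)propan-2-yl]furan-3-yl}-1,3-dioxolane
Product: 28 (2R,3S)-5-(1,3-dioxolan-2-yl)-2-(3,4,5-trimethoxyphenyl)-3-[(trityloxy)methyl]-2,3-dihydro-1-benzofuran-7-ol, via Ph3PAu cyclopropyl carbene 24 (not isolated), via Ph3PAu dienal carbene 25 (not isolated), via oxepine 26 (not isolated), via arene oxide 27 (not isolated)
Conditions: Ph3PAuNTf2 (3 mol %), 4 Å MS, CH2Cl2, −30 → 0 °C
Reagents that add atoms: none
Why: This is the gold-catalysed furan–yne phenol synthesis in its ynol ether variant, the reaction type that turns 2-(furan-2-yl)ethyl ethynyl ethers into 2,3-dihydrobenzofuran-7-ols. Monovalent gold binds the alkyne, whose oxygen-bearing carbon (C4') is the electrophilic end of a ketene-oxonium-like complex, and furan C2 (C3') attacks it 5-exo-dig, which closes ring C and gives 24. Cleavage of the furan C2–O bond and of one cyclopropane bond unravels 24 to 25, whose aldehyde oxygen adds to the carbene carbon (C5'), releasing gold and giving oxepine 26 (C5'–O). Disrotatory 6π closure of 26 to arene oxide 27 forms C5'–C6' and so closes ring B. Compound 27 opens at C6'–O because that cation is conjugated with the ring oxygen on C4', whereas a cation at C5' is not, and loss of H5' then leaves the hydroxyl on C5' only. No lasting stereocentre is formed: C7 and C8 take part in no bond change, and the syn array of 23 maps onto the trans ring. The step needs the furan to win over ring A, whose ortho carbon could also reach C4'; the furan is the better π-nucleophile, its tether has two sp3 carbons and closes without strain, and the acetal on furan C4 sits at a nodal position of the cation formed on attack. Low temperature and a fast catalyst should keep C7–O ionisation and the [3,3] shift behind, and the sieves exclude water that would hydrate the ynol ether.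

Step 12
Reactants: 28 (2R,3S)-5-(1,3-dioxolan-2-yl)-2-(3,4,5-trimethoxyphenyl)-3-[(trityloxy)methyl]-2,3-dihydro-1-benzofuran-7-ol
Product: 29 2-{(2R,3S)-7-methoxy-2-(3,4,5-trimethoxyphenyl)-3-[(trityloxy)methyl]-2,3-dihydro-1-benzofuran-5-yl}-1,3-dioxolane
Conditions: MeI, K2CO3, acetone, rt
Reagents that add atoms: iodomethane, CI
Why: Williamson methylation of the only acidic hydroxyl group; acetal, trityl ether and both stereocentres are inert to carbonate.

Step 13
Reactants: 29 2-{(2R,3S)-7-methoxy-2-(3,4,5-trimethoxyphenyl)-3-[(trityloxy)methyl]-2,3-dihydro-1-benzofuran-5-yl}-1,3-dioxolane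
Product: 30 (2R,3S)-3-(hydroxymethyl)-7-methoxy-2-(3,4,5-trimethoxyphenyl)-2,3-dihydro-1-benzofuran-5-carbaldehyde
Conditions: 2 M HCl, THF, rt
Reagents that add atoms: water, O
Why: Acid hydrolysis: the aryl dioxolane and the trityl ether both cleave through well-stabilised cations under conditions too mild to ionise C7–O. Should C7–O open reversibly, re-closure favours the trans ring, and C8 is not affected.

Step 14
Reactants: 30 (2R,3S)-3-(hydroxymethyl)-7-methoxy-2-(3,4,5-trimethoxyphenyl)-2,3-dihydro-1-benzofuran-5-carbaldehyde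
Product: 31 ethyl (E)-3-[(2R,3S)-3-(hydroxymethyl)-7-methoxy-2-(3,4,5-trimethoxyphenyl)-2,3-dihydro-1-benzofuran-5-yl]prop-2-enoate
Conditions: Ph3P=CHCO2Et, toluene, 80 °C
Reagents that add atoms: ethyl (triphenylphosphoranylidene)acetate, CCOC(=O)C=P(c1ccccc1)(c1ccccc1)c1ccccc1
Why: Wittig reaction with a stabilised ylide, which is E-selective with aromatic aldehydes and tolerates the free primary alcohol.

Step 15
Reactants: 31 ethyl (E)-3-[(2R,3S)-3-(hydroxymethyl)-7-methoxy-2-(3,4,5-trimethoxyphenyl)-2,3-dihydro-1-benzofuran-5-yl]prop-2-enoate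
Product: 32 (-)-(7R,8S,7'E)-3,4,5,5'-tetramethoxy-4',7-epoxy-8,3'-neolign-7'-ene-9,9'-diol
Conditions: i-Bu2AlH (4 equiv), CH2Cl2, −78 °C; H2O work-up
Reagents that add atoms: none
Why: 1,2-Reduction of the enoate to the allylic alcohol; one equivalent is consumed by the free hydroxyl group. The alkene geometry, the C7–O bond and both stereocentres are untouched at −78 °C.

## Compound list

1 | furan-3-carbaldehyde | O=Cc1ccoc1 | starting material
2 | lithium furan-3-yl(morpholin-4-yl)methanolate | [Li]OC(c1ccoc1)N1CCOCC1 | intermediate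
3 | lithium (5-lithiofuran-3-yl)(morpholin-4-yl)methanolate | [Li]OC(c1coc([Li])c1)N1CCOCC1 | intermediate
4 | lithium (5-iodofuran-3-yl)(morpholin-4-yl)methanolate | [Li]OC(c1coc(I)c1)N1CCOCC1 | intermediate
5 | 5-iodofuran-3-carbaldehyde | O=Cc1coc(I)c1 | intermediate
6 | 2-(5-iodofuran-3-yl)-1,3-dioxolane | Ic1cc(C2OCCO2)co1 | intermediate
7 | ethyl 2-[4-(1,3-dioxolan-2-yl)furan-2-yl]acetate | CCOC(=O)Cc1cc(C2OCCO2)co1 | intermediate
8 | 2-[4-(1,3-dioxolan-2-yl)furan-2-yl]acetic acid | OC(=O)Cc1cc(C2OCCO2)co1 | intermediate
9 | (4R)-4-benzyl-1,3-oxazolidin-2-one | O=C1N[C@H](Cc2ccccc2)CO1 | starting material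
10 | 2-[4-(1,3-dioxolan-2-yl)furan-2-yl]acetic pivalic anhydride | CC(C)(C)C(=O)OC(=O)Cc1cc(C2OCCO2)co1 | intermediate
11 | (4R)-4-benzyl-3-{2-[4-(1,3-dioxolan-2-yl)furan-2-yl]acetyl}-1,3-oxazolidin-2-one | O=C(Cc1cc(C2OCCO2)co1)N1[C@H](Cc2ccccc2)COC1=O | intermediate
12 | 3,4,5-trimethoxybenzaldehyde | COc1cc(C=O)cc(OC)c1OC | starting material
13 | (Z)-dibutylboron enolate of 11 | CCCCB(CCCC)O/C(=C\c1cc(C2OCCO2)co1)N1[C@H](Cc2ccccc2)COC1=O | intermediate
14 | O7-dibutylboron aldolate of 15 | COc1cc([C@H](OB(CCCC)CCCC)[C@H](C(=O)N2[C@H](Cc3ccccc3)COC2=O)c2cc(C3OCCO3)co2)cc(OC)c1OC | intermediate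
15 | (4R)-4-benzyl-3-{(2S,3R)-2-[4-(1,3-dioxolan-2-yl)furan-2-yl]-3-hydroxy-3-(3,4,5-trimethoxyphenyl)propanoyl}-1,3-oxazolidin-2-one | COc1cc([C@H](O)[C@H](C(=O)N2[C@H](Cc3ccccc3)COC2=O)c2cc(C3OCCO3)co2)cc(OC)c1OC | intermediate
16 | (1R,2S)-2-[4-(1,3-dioxolan-2-yl)furan-2-yl]-1-(3,4,5-trimethoxyphenyl)propane-1,3-diol | COc1cc([C@H](O)[C@H](CO)c2cc(C3OCCO3)co2)cc(OC)c1OC | intermediate
17 | (1R,2S)-2-[4-(1,3-dioxolan-2-yl)furan-2-yl]-1-(3,4,5-trimethoxyphenyl)-3-(trityloxy)propan-1-ol | COc1cc([C@H](O)[C@H](COC(c2ccccc2)(c2ccccc2)c2ccccc2)c2cc(C3OCCO3)co2)cc(OC)c1OC | intermediate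
18 | trichloroethylene | ClC=C(Cl)Cl | starting material
19 | potassium alkoxide of 17 | COc1cc([C@H](O[K])[C@H](COC(c2ccccc2)(c2ccccc2)c2ccccc2)c2cc(C3OCCO3)co2)cc(OC)c1OC | intermediate
20 | 2-{5-[(1R,2S)-1-{[(E)-1,2-dichloroethenyl]oxy}-1-(3,4,5-trimethoxyphenyl)-3-(trityloxy)propan-2-yl]furan-3-yl}-1,3-dioxolane | COc1cc([C@@H]([C@H](COC(c2ccccc2)(c2ccccc2)c2ccccc2)c2cc(C3OCCO3)co2)O/C(Cl)=C\Cl)cc(OC)c1OC | intermediate
21 | chloroethynyl ether corresponding to 23 | COc1cc([C@@H]([C@H](COC(c2ccccc2)(c2ccccc2)c2ccccc2)c2cc(C3OCCO3)co2)OC#CCl)cc(OC)c1OC | intermediate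
22 | lithium acetylide of 23 | COc1cc([C@@H]([C@H](COC(c2ccccc2)(c2ccccc2)c2ccccc2)c2cc(C3OCCO3)co2)OC#C[Li])cc(OC)c1OC | intermediate
23 | 2-{5-[(1R,2S)-1-(ethynyloxy)-1-(3,4,5-trimethoxyphenyl)-3-(trityloxy)propan-2-yl]furan-3-yl}-1,3-dioxolane (syn ethynyl ether, precursor of the key step) | COc1cc([C@@H]([C@H](COC(c2ccccc2)(c2ccccc2)c2ccccc2)c2cc(C3OCCO3)co2)OC#C)cc(OC)c1OC | intermediate
24 | Ph3PAu cyclopropyl carbene cation (ring C closed; cyclopropane from C4', furan C2 and furan C3; carbene on C5') | COc1cc([C@@H]2OC3(C=[Au][P+](c4ccccc4)(c4ccccc4)c4ccccc4)C4C(C5OCCO5)=COC34[C@H]2COC(c2ccccc2)(c2ccccc2)c2ccccc2)cc(OC)c1OC | intermediate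
25 | Ph3PAu dienal carbene cation (furan opened; aldehyde from furan C5 and O) | COc1cc([C@@H]2OC(C=[Au][P+](c3ccccc3)(c3ccccc3)c3ccccc3)=C(/C=C(\C=O)C3OCCO3)[C@H]2COC(c2ccccc2)(c2ccccc2)c2ccccc2)cc(OC)c1OC | intermediate
26 | oxepine fused to ring C | COc1cc([C@@H]2OC3=COC=C(C4OCCO4)C=C3[C@H]2COC(c2ccccc2)(c2ccccc2)c2ccccc2)cc(OC)c1OC | intermediate
27 | C5',C6'-arene oxide | COc1cc([C@@H]2OC3=C(C=C(C4OCCO4)C4OC34)[C@H]2COC(c2ccccc2)(c2ccccc2)c2ccccc2)cc(OC)c1OC | intermediate
28 | (2R,3S)-5-(1,3-dioxolan-2-yl)-2-(3,4,5-trimethoxyphenyl)-3-[(trityloxy)methyl]-2,3-dihydro-1-benzofuran-7-ol (product of the key step) | COc1cc([C@@H]2Oc3c(O)cc(C4OCCO4)cc3[C@H]2COC(c2ccccc2)(c2ccccc2)c2ccccc2)cc(OC)c1OC | intermediate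
29 | 2-{(2R,3S)-7-methoxy-2-(3,4,5-trimethoxyphenyl)-3-[(trityloxy)methyl]-2,3-dihydro-1-benzofuran-5-yl}-1,3-dioxolane | COc1cc([C@@H]2Oc3c(OC)cc(C4OCCO4)cc3[C@H]2COC(c2ccccc2)(c2ccccc2)c2ccccc2)cc(OC)c1OC | intermediate
30 | (2R,3S)-3-(hydroxymethyl)-7-methoxy-2-(3,4,5-trimethoxyphenyl)-2,3-dihydro-1-benzofuran-5-carbaldehyde | COc1cc([C@@H]2Oc3c(OC)cc(C=O)cc3[C@H]2CO)cc(OC)c1OC | intermediate
31 | ethyl (E)-3-[(2R,3S)-3-(hydroxymethyl)-7-methoxy-2-(3,4,5-trimethoxyphenyl)-2,3-dihydro-1-benzofuran-5-yl]prop-2-enoate | COc1cc([C@@H]2Oc3c(OC)cc(/C=C/C(=O)OCC)cc3[C@H]2CO)cc(OC)c1OC | intermediate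
32 | (-)-(7R,8S,7'E)-3,4,5,5'-tetramethoxy-4',7-epoxy-8,3'-neolign-7'-ene-9,9'-diol | COc1cc([C@@H]2Oc3c(OC)cc(/C=C/CO)cc3[C@H]2CO)cc(OC)c1OC | target

## Step count and least certain steps

Total step count: 15. Longest linear sequence: 15 steps (1 → 32). Compounds 9, 12 and 18 enter as purchased materials.

**Step 11 (key step).**
- *Main risk.* The C7–O bond may break heterolytically once gold has turned the ynol ether into a ketene-oxonium-like species, because ring A stabilises positive charge on C7. The tether would then fragment or the benzylic carbon would shift.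
- *Other risks.* The ortho carbon of ring A may attack C4'. The thermal [3,3] shift may compete, adventitious water may hydrate the alkyne, and trace acid may remove the trityl group so that O9 adds to the alkyne.
- *Fallback.* Ring B is bought instead of built, and ring C is closed at O–C7. The fallback sets out from 9 and 12 and comes back at 30.
  - 5-Iodovanillin F1 is converted with MOMCl and i-Pr2NEt into MOM ether F2, then acetalised as in step 2 to dioxolane F3.
  - F3 is coupled with BrZnCH2CO2Et as in step 3 to arylacetate F4, which is saponified to arylacetic acid F5.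
  - F5 is joined to 9 as in step 5 to give imide F6. The boron aldol with 12 as in step 6 gives aldol F7, and LiBH4 as in step 7 gives diol F8.
  - Warm 2 M HCl in THF removes the MOM group and the dioxolane and ionises the C7 carbinol. The freed C4' phenol closes ring C on the face away from the C9 hydroxymethyl group, which gives 30.

**Step 10.**
- *Risk.* The ynol ether may be lost during work-up and concentration. The routes are the [3,3] shift into ring A and the retro-ene cleavage that uses H8, both driven by the benzylic position of the ether.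
- *Fallback.* A storable, capped alkyne is isolated. The fallback sets out from 22 and comes back at 23. Acetylide 22 is quenched with Me3SiCl at −78 °C to give trimethylsilylethynyl ether F9, which can be purified on base-washed silica. The silyl group is removed with K2CO3 in MeOH at 0 °C directly before step 11.

**Step 9.**
- *Risk.* The hindered alkoxide may add to dichloroacetylene more slowly than this reagent decomposes, so conversion stays incomplete.
- *Fallback.* The two carbons are built on the oxygen one at a time, without KH. The fallback sets out from 17 and comes back at 21, inside step 10.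
  - Alcohol 17 is formylated with acetic formic anhydride and pyridine to formate F10.
  - F10 is dichloromethylenated with PPh3 and CCl4 in THF at 60 °C to 2,2-dichlorovinyl ether F11.
  - n-BuLi eliminates HCl from F11 to give 21, which is carried on to 22 and 23 in the same flask.

**Step 1.**
- *Risk.* Metalation may be incomplete or may occur at C2, because both α-protons are acidic. Iodine may also oxidise the amino alkoxide.
- *Fallback.* Regiocontrol is left to sterically governed C–H borylation. The fallback sets out from 1 and comes back at 7.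
  - Aldehyde 1 is acetalised as in step 2 to 2-(furan-3-yl)-1,3-dioxolane F12.
  - F12 is borylated with [Ir(OMe)(cod)]2, dtbpy and a deficit of B2pin2 at the unhindered α-position to give furylboronate F13.
  - F13 is coupled with ethyl bromoacetate in a Suzuki–Miyaura-type reaction (Pd(OAc)2, P(o-tol)3, K3PO4, THF/H2O) to give 7.

**Step 3.**
- *Risk.* Protodeiodination or homocoupling of the electron-rich iodofuran may outrun the coupling, and the zinc enolate may self-condense.
- *Fallback.* A copper-catalysed malonate arylation is followed by loss of one ester group. The fallback sets out from 6 and comes back at 7. Iodide 6 reacts with diethyl malonate (CuI, 2-picolinic acid, Cs2CO3, dioxane, rt to 40 °C) to give furylmalonate F14. A Krapcho dealkoxycarbonylation (LiCl, DMSO/H2O, 130 °C) then gives 7.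

## Further compounds

F1 | step 11 | 4-hydroxy-3-iodo-5-methoxybenzaldehyde (5-iodovanillin) | COc1cc(C=O)cc(I)c1O
F2 | step 11 | 3-iodo-5-methoxy-4-(methoxymethoxy)benzaldehyde | COCOc1c(I)cc(C=O)cc1OC
F3 | step 11 | 2-[3-iodo-5-methoxy-4-(methoxymethoxy)phenyl]-1,3-dioxolane | COCOc1c(I)cc(C2OCCO2)cc1OC
F4 | step 11 | ethyl 2-[5-(1,3-dioxolan-2-yl)-3-methoxy-2-(methoxymethoxy)phenyl]acetate | CCOC(=O)Cc1cc(C2OCCO2)cc(OC)c1OCOC
F5 | step 11 | 2-[5-(1,3-dioxolan-2-yl)-3-methoxy-2-(methoxymethoxy)phenyl]acetic acid | OC(=O)Cc1cc(C2OCCO2)cc(OC)c1OCOC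
F6 | step 11 | (4R)-4-benzyl-3-{2-[5-(1,3-dioxolan-2-yl)-3-methoxy-2-(methoxymethoxy)phenyl]acetyl}-1,3-oxazolidin-2-one | O=C(Cc1cc(C2OCCO2)cc(OC)c1OCOC)N1[C@H](Cc2ccccc2)COC1=O
F7 | step 11 | (4R)-4-benzyl-3-{(2R,3R)-2-[5-(1,3-dioxolan-2-yl)-3-methoxy-2-(methoxymethoxy)phenyl]-3-hydroxy-3-(3,4,5-trimethoxyphenyl)propanoyl}-1,3-oxazolidin-2-one | COc1cc([C@H](O)[C@H](C(=O)N2[C@H](Cc3ccccc3)COC2=O)c2cc(C3OCCO3)cc(OC)c2OCOC)cc(OC)c1OC
F8 | step 11 | (1R,2S)-2-[5-(1,3-dioxolan-2-yl)-3-methoxy-2-(methoxymethoxy)phenyl]-1-(3,4,5-trimethoxyphenyl)propane-1,3-diol | COc1cc([C@H](O)[C@H](CO)c2cc(C3OCCO3)cc(OC)c2OCOC)cc(OC)c1OC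
F9 | step 10 | 2-{5-[(1R,2S)-1-(3,4,5-trimethoxyphenyl)-1-{[(trimethylsilyl)ethynyl]oxy}-3-(trityloxy)propan-2-yl]furan-3-yl}-1,3-dioxolane | COc1cc([C@@H]([C@H](COC(c2ccccc2)(c2ccccc2)c2ccccc2)c2cc(C3OCCO3)co2)OC#C[Si](C)(C)C)cc(OC)c1OC
F10 | step 9 | (1R,2S)-2-[4-(1,3-dioxolan-2-yl)furan-2-yl]-1-(3,4,5-trimethoxyphenyl)-3-(trityloxy)propyl formate | COc1cc([C@@H]([C@H](COC(c2ccccc2)(c2ccccc2)c2ccccc2)c2cc(C3OCCO3)co2)OC=O)cc(OC)c1OC
F11 | step 9 | 2-{5-[(1R,2S)-1-[(2,2-dichloroethenyl)oxy]-1-(3,4,5-trimethoxyphenyl)-3-(trityloxy)propan-2-yl]furan-3-yl}-1,3-dioxolane | COc1cc([C@@H]([C@H](COC(c2ccccc2)(c2ccccc2)c2ccccc2)c2cc(C3OCCO3)co2)OC=C(Cl)Cl)cc(OC)c1OC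
F12 | step 1 | 2-(furan-3-yl)-1,3-dioxolane | C1COC(O1)c1ccoc1
F13 | step 1 | 2-[4-(1,3-dioxolan-2-yl)furan-2-yl]-4,4,5,5-tetramethyl-1,3,2-dioxaborolane | CC1(C)OB(OC1(C)C)c1cc(C2OCCO2)co1
F14 | step 3 | diethyl 2-[4-(1,3-dioxolan-2-yl)furan-2-yl]propanedioate | CCOC(=O)C(C(=O)OCC)c1cc(C2OCCO2)co1
A1 | alternative 1 | methyl 2-[5-bromo-3-methoxy-2-(3,4,5-trimethoxybenzyloxy)phenyl]-2-diazoacetate | COC(=O)C(=[N+]=[N-])c1cc(Br)cc(OC)c1OCc1cc(OC)c(OC)c(OC)c1
A2 | alternative 1 | methyl (2R,3S)-5-bromo-7-methoxy-2-(3,4,5-trimethoxyphenyl)-2,3-dihydro-1-benzofuran-3-carboxylate (cis) | COc1cc([C@@H]2Oc3c(OC)cc(Br)cc3[C@@H]2C(=O)OC)cc(OC)c1OC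
A3 | alternative 1 | methyl (2R,3R)-5-bromo-7-methoxy-2-(3,4,5-trimethoxyphenyl)-2,3-dihydro-1-benzofuran-3-carboxylate (trans) | COc1cc([C@@H]2Oc3c(OC)cc(Br)cc3[C@H]2C(=O)OC)cc(OC)c1OC
A4 | alternative 2 | methyl (E)-3-(3-iodo-5-methoxy-4-{[(1R)-1-(3,4,5-trimethoxyphenyl)prop-2-en-1-yl]oxy}phenyl)prop-2-enoate | COc1cc([C@@H](C=C)Oc2c(I)cc(/C=C/C(=O)OC)cc2OC)cc(OC)c1OC
A5 | alternative 2 | methyl (E)-3-[(2R,3S)-3-(hydroxymethyl)-7-methoxy-2-(3,4,5-trimethoxyphenyl)-2,3-dihydro-1-benzofuran-5-yl]prop-2-enoate | COc1cc([C@@H]2Oc3c(OC)cc(/C=C/C(=O)OC)cc3[C@H]2CO)cc(OC)c1OC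
A6 | alternative 3 | (2S)-2-(5-bromo-2-hydroxy-3-methoxyphenyl)-3-(4-hydroxy-3,5-dimethoxyphenyl)propan-1-ol | COc1cc(C[C@H](CO)c2cc(Br)cc(OC)c2O)cc(OC)c1O
A7 | alternative 3 | 4-[(2S)-2-(5-bromo-2-hydroxy-3-methoxyphenyl)-3-hydroxypropylidene]-2,6-dimethoxycyclohexa-2,5-dien-1-one | COC1=CC(=C[C@H](CO)c2cc(Br)cc(OC)c2O)C=C(OC)C1=O
A8 | alternative 3 | 4-[(2R,3S)-5-bromo-3-(hydroxymethyl)-7-methoxy-2,3-dihydro-1-benzofuran-2-yl]-2,6-dimethoxyphenol | COc1cc([C@@H]2Oc3c(OC)cc(Br)cc3[C@H]2CO)cc(OC)c1O
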